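All runs were generated by integration for substances that don't exist, noise included.

If you repeat this flask, watch how fast target grows per mole of reagent charged, not per equivalent.

| setting | Saturday's | Tuesday's | Sunday's | flask |
|---|---|---|---|---|
| substrate | 0.50 M | 0.50 M | 1 M | 0.50 M |
| reagent in the second phase | 1.5 equiv | 2.2 equiv | 3 equiv | 3.00 equiv |
| protic impurity | 0.50 M | 0.50 M | 0.50 M | 0.500 M |
| remark | run made earlier | run made earlier | run made earlier |  |
| time |  |  |  | 1.0 h |
| volume of the second phase over the first |  |  |  | 1.0 |

| run | time / min | target / % |
|---|---|---|
| Saturday's | 6.00 | 2 |
| Saturday's | 12.0 | 0 |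
| Saturday's | 20.0 | 1 |
| Saturday's | 25.0 | 4 |
| Saturday's | 30.0 | 2 |
| Saturday's | 40.0 | 8 |
| Tuesday's | 2.50 | 0 |
| Tuesday's | 8.00 | 2 |
| Tuesday's | 12.0 | 2 |
| Tuesday's | 20.0 | 2 |
| Tuesday's | 30.0 | 6 |
| Tuesday's | 40.0 | 7 |
| Sunday's | 3.00 | 0 |
| Sunday's | 5.00 | 1 |
| Sunday's | 10.0 | 3 |
| Sunday's | 20.0 | 6 |
| Sunday's | 40.0 | 14 |

(readings scatter by 1.5 percentage points)

- in the second phase: reagent in the second phase; everything else is in the first
- charges count per volume of the first phase; a concentration in a rate is the amount of a species over the volume of its own phase; every rate counts per litre of the first phase
- steps thought possible: reagent in the reaction phase + protic impurity -> quenched reagent; substrate + reagent in the reaction phase -> target; reagent in the reaction phase + target -> over-reacted product; reagent in the reaction phase <-> reagent in the second phase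
- the earlier runs hold the two phases in the same ratio of volumes as the flask asked about

- larch: doubling the transfer coefficient of the reagent in the second phase, all else as stated
- alder: doubling the amount of reagent in the second phase, all else as stated

- how much target there is at 1.0 h, in percent of the substrate charged
- the change that raises the amount of target at 1.0 h, in percent of the substrate charged most ("none" if none brings more than 2 percentage points) (larch / alder / none)
- amount of target at 1.0 h, in percent of the substrate charged, after larch

Start with Sunday's run, which has the flask's equivalents. Stretch its 14 % at 40.0 min to 1.0 h and you get 21.0 %. Now object: equivalents count on substrate, so the flask's charge is 1.50 M and Sunday's is 3.00 M, twice that. Assume c(reagent in the reaction phase) follows the molar charge, and halve the figure to 10.5 %. Object again: that rests on one reading. Saturday's run, scaled the same way, gives 24.0 %, but its 8 % carries a scatter of 1.5 percentage points, and the scaling stretches that too.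

So pool the runs. Add the last readings of the three runs and divide by the sum of molar charge times time. This gives the charge yield constant, 0.00149 L mol⁻¹ min⁻¹, the fraction of substrate turned to target per minute per mole of reagent charged per litre. For the flask it gives 13.5 %. Two objections remain, and they pull opposite ways. The curves bend upward, which favours a higher figure. By this estimate substrate falls to 86.5 %, which favours a lower one. Both look small, so keep 13.5 %. For alder, the doubled charge doubles this to 27.0 %. Larch doubles the exchange in both directions and adds no reagent. Take 27.0 % as a generous guess for it and put alder first.

The forecast says 14 %, a little above this reckoning, with alder best and 24 % after larch. It holds that “Doubling the reagent raises the feed equally and also resists depletion and any partition limit”.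

The flask gives 14.5 %, and alder is best: it adds 9.5 points against 6.7 points for larch, which reaches 21.2 %.

reagent in the reaction phase + protic impurity → quenched reagent (k = 0.131 L mol⁻¹ min⁻¹); substrate + reagent in the reaction phase → target (k = 0.0920 L mol⁻¹ min⁻¹); reagent in the reaction phase + target → over-reacted product (k = 0.128 L mol⁻¹ min⁻¹); reagent in the reaction phase ⇌ reagent in the second phase, rate k4*([reagent in the reaction phase] - [reagent in the second phase]/K4) per volume of the first phase (partition coefficient = 5.84, kL = 0.0198 min⁻¹) At 1.00 h, reagent in the reaction phase is made at 0.992 of the rate it is used up, each step taken net, a quasi-steady state, and stands at 0.0363 M. Read from this flask, the charge yield constant is 0.00161 L mol⁻¹ min⁻¹. Applied to the same flask read at 2.5 h, the pooled 0.00149 L mol⁻¹ min⁻¹ gives 33.5 %. That flask holds 26.8 % target and 10.7 % over-reacted product.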